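**Retrosynthetic overview**

1. Labdane numbering is used (ring A = C1–C5, C10; ring B = C5–C10). The C8 acetate and C15 acid come from a hydroxy ester; H-9 from hydroxyl-directed hydrogenation of a C9=C11 alkylidene; the C8 carbinol from methyl addition to an 8-ketone; C9=C11 from aldol condensation of a C8=C9 enol silane with a C11–C15 aldehyde whose C13 comes from (R)-methyl hydrogen 3-methylglutarate.
2. Key disconnection C1–C10: ring A is closed onto a ring-B 3-methylcyclohex-2-enone by nickel-catalysed reductive cyclisation of a C1 bromide. Two electrophilic carbons are joined, and the step gives the C10 quaternary centre and the C8=C9 enol silane together.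
3. Enabling feature: C10 is β to the C8 oxygen (C8–C9–C10) and adjacent to C5, whose C4(CH3)2 arm carries C1–C3. A ring closed from that arm onto the C9=C10 enone can only be cis-fused, and the A/B fusion of the target (H-5 and CH3-20 on the same face) is cis.
4. Ring B with C4, C18 and C19 comes from (+)-nopinone: cleaving its cyclobutane leaves ring B (nopinone C5 = C5, bridging CH2 = C10, C(CH3)2 bridge = C4, C=O = C8). Allylation, desaturation, methylation and hydrobromination follow.
5. Order of ring formation: ring B (chiral pool) first, ring A in the key step.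

Key step: step 6

Remark: the target SMILES specifies a cis-fused decalin (5R,10S; H-5 and CH3-20 syn), the 5-epimer of the usual labdane series, and the route is built for that isomer; (+)-nopinone and (R)-methyl hydrogen 3-methylglutarate are taken as commercial materials of high enantiomeric purity.

**Route**

Step 1
Reactants: 1 (+)-nopinone, (1R,5S)-6,6-dimethylbicyclo[3.1.1]heptan-2-one
Product: 2 (S)-4-(2-acetoxypropan-2-yl)cyclohex-1-en-1-yl acetate
Conditions: Ac2O, BF3·OEt2, Zn(OAc)2, rt
Reagents that add atoms: acetic anhydride, CC(=O)OC(C)=O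
Why: Lewis-acid-promoted fragmentation of the strained cyclobutane bond α to the ketone (acid-mediated cyclobutane cleavage of a pinanone) should give a tertiary cation and an enolate that are both acetylated; the enol acetate can only form toward the former bridgehead (future C9) and the C5 stereocenter is not touched.

Step 2
Reactants: 2 (S)-4-(2-acetoxypropan-2-yl)cyclohex-1-en-1-yl acetate
Product: 3 (S)-4-(2-methylpent-4-en-2-yl)cyclohex-1-en-1-yl acetate
Conditions: allylSiMe3, TiCl4, CH2Cl2, −78 °C
Reagents that add atoms: allyltrimethylsilane, C=CC[Si](C)(C)C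
Why: Hosomi–Sakurai-type SN1 allylation: TiCl4 ionises the tertiary acetate and the allylsilane traps the cation to build the C4 quaternary carbon with C3–C1 attached, while the far less nucleophilic enol acetate should survive at −78 °C; no stereocenter is formed.

Step 3
Reactants: 3 (S)-4-(2-methylpent-4-en-2-yl)cyclohex-1-en-1-yl acetate
Product: 4 (S)-4-(2-methylpent-4-en-2-yl)cyclohex-2-en-1-one
Conditions: Pd(OAc)2 (cat.), dppe (cat.), Bu3SnOMe (cat.), allyl methyl carbonate, MeCN, 80 °C
Reagents that add atoms: none
Why: Tsuji dehydrogenation of an enol acetate: the tin enolate formed in situ passes to a palladium enolate at C9 whose only β-hydrogens are on C10, so the C9=C10 enone should form with the γ-stereocenter C5 intact.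

Step 4
Reactants: 4 (S)-4-(2-methylpent-4-en-2-yl)cyclohex-2-en-1-one
Product: 6 (R)-3-methyl-4-(2-methylpent-4-en-2-yl)cyclohex-2-en-1-one, via trimethylsilyl enol ether 5 (not isolated)
Conditions: Me2CuLi, Me3SiCl, THF, −78 °C; then Pd(OAc)2, MeCN, rt
Reagents that add atoms: lithium dimethylcuprate, [Li+].C[Cu-]C
Why: Cuprate conjugate addition with silyl trapping (methyl enters anti to the C5 substituent) followed by Saegusa–Ito oxidation of the regiodefined enol silane should return the enone with C10 methylated; the transient C10 stereocenter is erased and C5 is untouched.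

Step 5
Reactants: 6 (R)-3-methyl-4-(2-methylpent-4-en-2-yl)cyclohex-2-en-1-one
Product: 7 (R)-4-(5-bromo-2-methylpentan-2-yl)-3-methylcyclohex-2-en-1-one
Conditions: HBr (gas), (PhCO2)2 (cat.), hexane, 0 °C
Reagents that add atoms: hydrogen bromide, Br
Why: Kharasch anti-Markovnikov radical-chain hydrobromination: the electrophilic bromine atom adds to the terminal carbon of the electron-rich monosubstituted alkene in preference to the electron-poor enone, giving the primary C1 bromide; no stereocenter is formed.

Step 6
Reactants: 7 (R)-4-(5-bromo-2-methylpentan-2-yl)-3-methylcyclohex-2-en-1-one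
Product: 8 triethyl{[(4aR,8aS)-5,5,8a-trimethyl-3,4,4a,5,6,7,8,8a-octahydronaphthalen-2-yl]oxy}silane
Conditions: NiCl2(dme) (10 mol%), neocuproine (10 mol%), Mn powder, Et3SiCl, DMF, 40 °C, 0.02 M
Reagents that add atoms: chlorotriethylsilane, CC[Si](CC)(CC)Cl
Why: Manganese reduces the nickel salt to zerovalent nickel, which with Et3SiCl turns the enone into a (1-triethylsiloxy)allylnickel species while halogen-atom abstraction from the C1–Br bond gives the primary C1 radical; capture of this radical at nickel and C–C reductive elimination (or its direct addition to C10 followed by reduction and silylation of the α-keto radical) forms the C1–C10 bond and releases the silyl enol ether. The closest known reaction type is the intermolecular nickel-catalysed reductive conjugate addition of primary alkyl bromides to cyclic enones with chlorosilane trapping, a union of two electrophilic carbons. Ring A closes in the 6-exo-trig mode, the attacked C9=C10 bond lying outside the new ring. The new quaternary stereocenter C10 is controlled by C5: the C4 arm can bring C1 to C10 only perpendicular to the enone plane and on its own face, so C1 and C4 end up cis on ring B and CH3-20 and H-5 syn (10S), which is the ring fusion of the target. The step needs cyclisation to outrun reduction or dimerisation of the radical and attack at C10 instead of C9; the gem-dimethyl group on C4, the polarity match of the alkyl radical with the enone β-carbon, the six-membered transition state and high dilution should secure this. The enol silane is delivered regiodefined at C8=C9, which is what allows the side chain to be attached at C9 in step 10.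

Step 7
Reactants: 9 (R)-methyl hydrogen 3-methylglutarate, (3R)-5-methoxy-3-methyl-5-oxopentanoic acid
Product: 11 (S)-4-methyloxan-2-one, via lithium 5-hydroxy-3-methylpentanoate 10 (not isolated)
Conditions: LiBH4, THF, 0 °C to rt; then 2 M HCl
Reagents that add atoms: none
Why: Chemoselective borohydride reduction of the ester arm (the lithium carboxylate is inert) and acid-induced lactonisation; the stereocenter is untouched, and the former free-acid arm becomes C14–C15.

Step 8
Reactants: 11 (S)-4-methyloxan-2-one
Product: 12 methyl (S)-5-hydroxy-3-methylpentanoate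
Conditions: MeOH, H2SO4 (cat.), 65 °C; NaHCO3
Reagents that add atoms: methanol, CO
Why: Acid-catalysed ring-opening transesterification of the δ-lactone; the crude hydroxy ester is to be oxidised at once to avoid relactonisation.

Step 9
Reactants: 12 methyl (S)-5-hydroxy-3-methylpentanoate
Product: 13 methyl (S)-3-methyl-5-oxopentanoate
Conditions: TEMPO (cat.), PhI(OAc)2, CH2Cl2, rt
Reagents that add atoms: none
Why: Oxoammonium-mediated oxidation of the primary alcohol stops at the aldehyde, and the β-stereocenter cannot epimerise.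

Step 10
Reactants: 8 triethyl{[(4aR,8aS)-5,5,8a-trimethyl-3,4,4a,5,6,7,8,8a-octahydronaphthalen-2-yl]oxy}silane; 13 methyl (S)-3-methyl-5-oxopentanoate
Product: 14 methyl (3S)-5-hydroxy-3-methyl-5-[(1S,4aR,8aS)-5,5,8a-trimethyl-2-oxodecahydronaphthalen-1-yl]pentanoate (both carbinol epimers)
Conditions: TiCl4, CH2Cl2, −78 °C
Reagents that add atoms: none
Why: Mukaiyama aldol addition: the C9–C11 bond can form only at C9 because the enol silane regiochemistry was fixed in step 6; the aldehyde should add on the open β face, and the new C9 and C11 stereocenters are both erased in step 11.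

Step 11
Reactants: 14 methyl (3S)-5-hydroxy-3-methyl-5-[(1S,4aR,8aS)-5,5,8a-trimethyl-2-oxodecahydronaphthalen-1-yl]pentanoate
Product: 16 methyl (3S)-3-methyl-5-[(4aR,8aS)-5,5,8a-trimethyl-2-oxooctahydronaphthalen-1(2H)-ylidene]pentanoate, via mesylate 15 (not isolated)
Conditions: MsCl, Et3N, CH2Cl2, 0 °C; then DBU, rt
Reagents that add atoms: none
Why: Mesylation and E1cB elimination should give the conjugated exocyclic C9=C11 enone; the alkene geometry is of no consequence because C11 later becomes CH2.

Step 12
Reactants: 16 methyl (3S)-3-methyl-5-[(4aR,8aS)-5,5,8a-trimethyl-2-oxooctahydronaphthalen-1(2H)-ylidene]pentanoate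
Product: 17 methyl (3S)-5-[(2R,4aR,8aS)-2-hydroxy-2,5,5,8a-tetramethyloctahydronaphthalen-1(2H)-ylidene]-3-methylpentanoate
Conditions: MeLi, CeCl3, THF, −78 °C
Reagents that add atoms: methyllithium, [Li]C
Why: Organocerium 1,2-addition (weakly basic, and expected to take the ketone before the methyl ester at −78 °C): with C9 still planar the only facial bias at C8 is the C1 methylene of ring A, which is axial on ring B and syn-axial to C8 on the α face, so methyl should enter from the β face, giving CH3-17 β and OH α (8R).

Step 13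
Reactants: 17 methyl (3S)-5-[(2R,4aR,8aS)-2-hydroxy-2,5,5,8a-tetramethyloctahydronaphthalen-1(2H)-ylidene]-3-methylpentanoate
Product: 18 methyl (3S)-5-[(1R,2R,4aR,8aS)-2-hydroxy-2,5,5,8a-tetramethyldecahydronaphthalen-1-yl]-3-methylpentanoate
Conditions: H2 (1 atm), [Ir(cod)(PCy3)(py)]PF6 (10 mol%), CH2Cl2, rt
Reagents that add atoms: none
Why: Hydroxyl-directed hydrogenation with the cationic iridium catalyst: the metal bound to the 8α-hydroxyl should deliver hydrogen to the α face of the C9=C11 alkene, placing H-9 α and the side chain β (9R), the less stable epimer that an undirected reduction would not give.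

Step 14
Reactants: 18 methyl (3S)-5-[(1R,2R,4aR,8aS)-2-hydroxy-2,5,5,8a-tetramethyldecahydronaphthalen-1-yl]-3-methylpentanoate
Product: 19 methyl (3S)-5-[(1R,2R,4aR,8aS)-2-acetoxy-2,5,5,8a-tetramethyldecahydronaphthalen-1-yl]-3-methylpentanoate
Conditions: Ac2O, Sc(OTf)3 (cat.), MeCN, −20 °C
Reagents that add atoms: acetic anhydride, CC(=O)OC(C)=O
Why: Lewis-acid-catalysed acylation of a hindered tertiary alcohol at low temperature should proceed with retention at C8 (O-acylation) and without elimination.

Step 15
Reactants: 19 methyl (3S)-5-[(1R,2R,4aR,8aS)-2-acetoxy-2,5,5,8a-tetramethyldecahydronaphthalen-1-yl]-3-methylpentanoate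
Product: 21 (3S)-5-[(1R,2R,4aR,8aS)-2-acetoxy-2,5,5,8a-tetramethyldecahydronaphthalen-1-yl]-3-methylpentanoic acid, via lithium carboxylate 20 (not isolated)
Conditions: LiOH, THF/H2O, 0 °C to rt; then 1 M HCl
Reagents that add atoms: lithium hydroxide, [Li+].[OH-]
Why: Chemoselective saponification: the unhindered methyl ester should be cleaved while the hindered tertiary acetate, which is very slow to hydrolyse, is kept; no stereocenter is affected.

**Compound list**

1 | (+)-nopinone, (1R,5S)-6,6-dimethylbicyclo[3.1.1]heptan-2-one | O=C1CC[C@H]2C[C@@H]1C2(C)C | starting material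
2 | (S)-4-(2-acetoxypropan-2-yl)cyclohex-1-en-1-yl acetate | CC(=O)OC1=CC[C@H](CC1)C(C)(C)OC(C)=O | intermediate
3 | (S)-4-(2-methylpent-4-en-2-yl)cyclohex-1-en-1-yl acetate | CC(=O)OC1=CC[C@H](CC1)C(C)(C)CC=C | intermediate
4 | (S)-4-(2-methylpent-4-en-2-yl)cyclohex-2-en-1-one | O=C1C=C[C@H](CC1)C(C)(C)CC=C | intermediate
5 | trimethyl{[(3R,4S)-3-methyl-4-(2-methylpent-4-en-2-yl)cyclohex-1-en-1-yl]oxy}silane | C[Si](C)(C)OC1=C[C@H](C)[C@H](CC1)C(C)(C)CC=C | intermediate
6 | (R)-3-methyl-4-(2-methylpent-4-en-2-yl)cyclohex-2-en-1-one | O=C1C=C(C)[C@H](CC1)C(C)(C)CC=C | intermediate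
7 | (R)-4-(5-bromo-2-methylpentan-2-yl)-3-methylcyclohex-2-en-1-one | O=C1C=C(C)[C@H](CC1)C(C)(C)CCCBr | intermediate
8 | triethyl{[(4aR,8aS)-5,5,8a-trimethyl-3,4,4a,5,6,7,8,8a-octahydronaphthalen-2-yl]oxy}silane | CC[Si](CC)(CC)OC1=C[C@@]2(C)CCCC(C)(C)[C@H]2CC1 | intermediate
9 | (R)-methyl hydrogen 3-methylglutarate, (3R)-5-methoxy-3-methyl-5-oxopentanoic acid | COC(=O)C[C@H](C)CC(=O)O | starting material
10 | lithium (3S)-5-hydroxy-3-methylpentanoate | [Li+].[O-]C(=O)C[C@@H](C)CCO | intermediate
11 | (S)-4-methyloxan-2-one | O=C1C[C@@H](C)CCO1 | intermediate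
12 | methyl (S)-5-hydroxy-3-methylpentanoate | COC(=O)C[C@@H](C)CCO | intermediate
13 | methyl (S)-3-methyl-5-oxopentanoate | COC(=O)C[C@@H](C)CC=O | intermediate
14 | methyl (3S)-5-hydroxy-3-methyl-5-[(1S,4aR,8aS)-5,5,8a-trimethyl-2-oxodecahydronaphthalen-1-yl]pentanoate | O=C1CC[C@@H]2C(C)(C)CCC[C@]2(C)[C@H]1C(O)C[C@H](C)CC(=O)OC | intermediate
15 | methyl (3S)-3-methyl-5-(methylsulfonyloxy)-5-[(1S,4aR,8aS)-5,5,8a-trimethyl-2-oxodecahydronaphthalen-1-yl]pentanoate | O=C1CC[C@@H]2C(C)(C)CCC[C@]2(C)[C@H]1C(OS(C)(=O)=O)C[C@H](C)CC(=O)OC | intermediate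
16 | methyl (3S)-3-methyl-5-[(4aR,8aS)-5,5,8a-trimethyl-2-oxooctahydronaphthalen-1(2H)-ylidene]pentanoate | O=C1CC[C@@H]2C(C)(C)CCC[C@]2(C)C1=CC[C@H](C)CC(=O)OC | intermediate
17 | methyl (3S)-5-[(2R,4aR,8aS)-2-hydroxy-2,5,5,8a-tetramethyloctahydronaphthalen-1(2H)-ylidene]-3-methylpentanoate | O[C@]1(C)CC[C@@H]2C(C)(C)CCC[C@]2(C)C1=CC[C@H](C)CC(=O)OC | intermediate
18 | methyl (3S)-5-[(1R,2R,4aR,8aS)-2-hydroxy-2,5,5,8a-tetramethyldecahydronaphthalen-1-yl]-3-methylpentanoate | O[C@]1(C)CC[C@@H]2C(C)(C)CCC[C@]2(C)[C@H]1CC[C@H](C)CC(=O)OC | intermediate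
19 | methyl (3S)-5-[(1R,2R,4aR,8aS)-2-acetoxy-2,5,5,8a-tetramethyldecahydronaphthalen-1-yl]-3-methylpentanoate | CC(=O)O[C@]1(C)CC[C@@H]2C(C)(C)CCC[C@]2(C)[C@H]1CC[C@H](C)CC(=O)OC | intermediate
20 | lithium (3S)-5-[(1R,2R,4aR,8aS)-2-acetoxy-2,5,5,8a-tetramethyldecahydronaphthalen-1-yl]-3-methylpentanoate | CC(=O)O[C@]1(C)CC[C@@H]2C(C)(C)CCC[C@]2(C)[C@H]1CC[C@H](C)CC(=O)[O-].[Li+] | intermediate
21 | (3S)-5-[(1R,2R,4aR,8aS)-2-acetoxy-2,5,5,8a-tetramethyldecahydronaphthalen-1-yl]-3-methylpentanoic acid, CNP0470037.1 | CC(=O)O[C@]1(C)CC[C@@H]2C(C)(C)CCC[C@]2(C)[C@H]1CC[C@H](C)CC(=O)O | target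

**Step count**

Total steps: 15. Longest linear sequence: 12 (steps 1–6 and 10–15, from nopinone).

**Steps most likely to fail, with fallbacks**

Step 6. Ring closure onto the fully substituted enone carbon may be slow, so that hydrodebromination or intermolecular reductive coupling of the alkyl radical outruns cyclisation. The fallback makes the quaternary centre by cuprate addition instead; it sets out from 4 and comes back at 8. Compound 4 is hydrobrominated as in step 5 to (S)-4-(5-bromo-2-methylpentan-2-yl)cyclohex-2-en-1-one F1. The same nickel-catalysed reductive cyclisation, now onto an unsubstituted enone carbon and so closer to intermolecular precedent, should give triethyl{[(4aS)-5,5-dimethyl-3,4,4a,5,6,7,8,8a-octahydronaphthalen-2-yl]oxy}silane F2, whose ring-fusion configuration does not matter. Saegusa–Ito oxidation with Pd(OAc)2 then gives the octalone (4aR)-5,5-dimethyl-4,4a,5,6,7,8-hexahydronaphthalen-2(3H)-one F3. Conjugate addition of Me2CuLi with Et3SiCl trapping, which on such octalones is expected to place the angular methyl cis to H-4a, returns 8.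

Step 13. The iridium catalyst may fail to engage the hindered axial tertiary hydroxyl, so that hydrogen arrives from the open β face (poor facial selectivity), or the tertiary allylic alcohol may ionise. The fallback sets C9 by C–C bond formation on the β face; it sets out from 8 and lactone 11 and comes back at 18. Lactone 11 is opened with PhSNa in DMF and the carboxylate methylated with MeI to give methyl (3R)-3-methyl-5-(phenylsulfanyl)pentanoate F4. N-Chlorosuccinimide converts it into methyl (3R)-5-chloro-3-methyl-5-(phenylsulfanyl)pentanoate F5. TiCl4-mediated phenylthioalkylation of enol silane 8 with F5 should attach the chain on the β face of C9 and give methyl (3R)-3-methyl-5-(phenylsulfanyl)-5-[(1R,4aR,8aS)-5,5,8a-trimethyl-2-oxodecahydronaphthalen-1-yl]pentanoate F6. Desulfurisation with Raney Ni gives methyl (3S)-3-methyl-5-[(1R,4aR,8aS)-5,5,8a-trimethyl-2-oxodecahydronaphthalen-1-yl]pentanoate F7. MeLi/CeCl3 addition then gives 18, though facial selectivity at C8 is less secure here because the axial C9 chain now flanks the β face.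

Step 2. Proton loss from the tertiary cation (formation of an isopropenyl group) or Lewis-acid cleavage of the enol acetate may compete with capture by the allylsilane. The fallback forms the C4–C3 bond by a radical; it sets out from 1 and comes back at 4. Me3SiI opens nopinone to {[(4S)-4-(2-iodopropan-2-yl)cyclohex-1-en-1-yl]oxy}trimethylsilane F8. Radical allylation with allylSnBu3 and AIBN gives trimethyl{[(4S)-4-(2-methylpent-4-en-2-yl)cyclohex-1-en-1-yl]oxy}silane F9. Saegusa–Ito oxidation with Pd(OAc)2 gives 4 directly.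

**Further compounds**

F1 | step 6 | (S)-4-(5-bromo-2-methylpentan-2-yl)cyclohex-2-en-1-one | O=C1C=C[C@H](CC1)C(C)(C)CCCBr
F2 | step 6 | triethyl{[(4aS)-5,5-dimethyl-3,4,4a,5,6,7,8,8a-octahydronaphthalen-2-yl]oxy}silane | CC[Si](CC)(CC)OC1=CC2CCCC(C)(C)[C@H]2CC1
F3 | step 6 | (4aR)-5,5-dimethyl-4,4a,5,6,7,8-hexahydronaphthalen-2(3H)-one | O=C1C=C2CCCC(C)(C)[C@H]2CC1
F4 | step 13 | methyl (3R)-3-methyl-5-(phenylsulfanyl)pentanoate | COC(=O)C[C@@H](C)CCSc1ccccc1
F5 | step 13 | methyl (3R)-5-chloro-3-methyl-5-(phenylsulfanyl)pentanoate | COC(=O)C[C@@H](C)CC(Cl)Sc1ccccc1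
F6 | step 13 | methyl (3R)-3-methyl-5-(phenylsulfanyl)-5-[(1R,4aR,8aS)-5,5,8a-trimethyl-2-oxodecahydronaphthalen-1-yl]pentanoate | O=C1CC[C@@H]2C(C)(C)CCC[C@]2(C)[C@H]1C(Sc1ccccc1)C[C@H](C)CC(=O)OC
F7 | step 13 | methyl (3S)-3-methyl-5-[(1R,4aR,8aS)-5,5,8a-trimethyl-2-oxodecahydronaphthalen-1-yl]pentanoate | O=C1CC[C@@H]2C(C)(C)CCC[C@]2(C)[C@H]1CC[C@H](C)CC(=O)OC
F8 | step 2 | {[(4S)-4-(2-iodopropan-2-yl)cyclohex-1-en-1-yl]oxy}trimethylsilane | C[Si](C)(C)OC1=CC[C@H](CC1)C(C)(C)I
F9 | step 2 | trimethyl{[(4S)-4-(2-methylpent-4-en-2-yl)cyclohex-1-en-1-yl]oxy}silane | C[Si](C)(C)OC1=CC[C@H](CC1)C(C)(C)CC=C
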